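**Plan**

1. Retrosynthesis: after removal of the silyl and benzyl ethers, the Cα–H bond is traced back to an (E)-benzylidene lactone. The lactone carbonyl carbon lies between the ring oxygen and Cα, so its two bonds (O–C(=O) and C(=O)–Cα) are cut to CO and a homopropargylic alcohol. In that alcohol the OH sits on the CH2 attached to Cβ, and the two alkyne carbons are Cα and the benzylic carbon on ring B.
2. The ring B–alkyne bond is cut next (Sonogashira) into a ring A/B aryl bromide and a ring C/D alkynol. The C≡CH, CH2OH and CH2–ring C arms of the alkynol go back to a Weinreb amide, an auxiliary-directed hydroxymethylation and a Heck reaction of a ring C bromide.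
3. Both halves go back, by cutting the carbinol–CH(aryl) bond (aldol), to one arylacetyl oxazolidinone imide and O-benzylvanillin. The imide comes from 5-bromo-o-vanillin by one-carbon homologation.
4. Forward order: common imide; anti aldol to the open ring A/B diol; syn aldol and cationic closure of the dihydrobenzofuran (first ring); side chain to the alkynol; Sonogashira union; CO lactonisation (second ring); reduction at Cα, desilylation, hydrogenolysis.
5. Stereochemistry: both centres of the open diol come from a magnesium-catalysed anti aldol on the (S)-benzyloxazolidinone. C3 of the dihydrobenzofuran comes from a boron syn aldol on the same imide and C2 from trans-selective ring closure. Cβ comes from titanium-enolate hydroxymethylation on the (R)-auxiliary, and Cα from base equilibration trans to Cβ.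

Key step: step 20

Labels: ring A is the guaiacyl ring on the carbinol carbon, ring B the phenol ring that carries the lactone CH2, ring C the benzo ring of the dihydrobenzofuran, ring D its 2-aryl group. DBF stands for the (2S,3R)-2-(4-benzyloxy-3-methoxyphenyl)-3-[(tert-butyldiphenylsilyloxy)methyl]-7-methoxy-2,3-dihydrobenzofuran-5-yl residue. ArL stands for the 3-[(1S,2S)-1-(4-benzyloxy-3-methoxyphenyl)-1,3-bis(tert-butyldimethylsilyloxy)propan-2-yl]-5-methoxy-4-(triisopropylsilyloxy)phenyl residue.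

Assumption: the magnesium-catalysed aldol of the arylacetyl imide is taken to follow the same chelate-controlled facial preference as the parent propionyl imides.

**Route**

Step 1
Reactants: 1 5-bromo-2-hydroxy-3-methoxybenzaldehyde
Product: 2 5-bromo-3-methoxy-2-(triisopropylsilyloxy)benzaldehyde
Conditions: TIPSCl, imidazole, DMF, rt
Reagents that add atoms: chlorotriisopropylsilane, CC(C)[Si](Cl)(C(C)C)C(C)C
Why: Phenol O-silylation; the hindered aryl triisopropylsilyl ether should survive ylide, acid, hydride and palladium chemistry and still fall to fluoride, which suits both halves.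

Step 2
Reactants: 2 5-bromo-3-methoxy-2-(triisopropylsilyloxy)benzaldehyde
Product: 3 [4-bromo-2-methoxy-6-(2-methoxyethenyl)phenoxy]triisopropylsilane (E/Z mixture)
Conditions: Ph3P(CH2OMe)Cl, KN(SiMe3)2, THF, 0 °C to rt
Reagents that add atoms: (methoxymethyl)triphenylphosphonium chloride, COC[P+](c1ccccc1)(c1ccccc1)c1ccccc1.[Cl-]
Why: Wittig methoxymethylenation adds the one extra carbon as an enol ether (a masked arylacetaldehyde), and the non-nucleophilic base leaves the aryl silyl ether and the bromide alone.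

Step 3
Reactants: 3 [4-bromo-2-methoxy-6-(2-methoxyethenyl)phenoxy]triisopropylsilane
Product: 5 2-[5-bromo-3-methoxy-2-(triisopropylsilyloxy)phenyl]acetic acid, via arylacetaldehyde 4 (not isolated)
Conditions: 2 M HCl, THF, 40 °C; then NaH2PO4, 2-methyl-2-butene, NaClO2, t-BuOH/H2O, 0 °C to rt
Reagents that add atoms: water, O; sodium chlorite, [Na+].[O-]Cl=O
Why: Acid hydrolysis of the enol ether followed in the same pot by Pinnick oxidation converts the labile arylacetaldehyde directly into the arylacetic acid, with 2-methyl-2-butene scavenging hypochlorite to protect the electron-rich ring.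

Step 4
Reactants: 5 2-[5-bromo-3-methoxy-2-(triisopropylsilyloxy)phenyl]acetic acid; 6 (S)-4-benzyl-2-oxazolidinone
Product: 8 (4S)-4-benzyl-3-{2-[5-bromo-3-methoxy-2-(triisopropylsilyloxy)phenyl]acetyl}oxazolidin-2-one, via mixed pivalic anhydride 7 (not isolated)
Conditions: PivCl, Et3N, THF, −20 °C; then 6, LiCl, rt
Reagents that add atoms: none
Why: N-acylation of the oxazolidinone through the mixed pivalic anhydride under LiCl/Et3N activation, which avoids an organolithium base in the presence of the aryl bromide.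

Step 5
Reactants: 8 (4S)-4-benzyl-3-{2-[5-bromo-3-methoxy-2-(triisopropylsilyloxy)phenyl]acetyl}oxazolidin-2-one; 9 4-benzyloxy-3-methoxybenzaldehyde
Product: 11 (4S)-4-benzyl-3-{(2R,3S)-3-(4-benzyloxy-3-methoxyphenyl)-2-[5-bromo-3-methoxy-2-(triisopropylsilyloxy)phenyl]-3-hydroxypropanoyl}oxazolidin-2-one, via trimethylsilyl ether 10 (not isolated)
Conditions: MgCl2 (20 mol%), Et3N, TMSCl, EtOAc, rt; then citric acid, MeOH, rt
Reagents that add atoms: none
Why: Magnesium-catalysed direct anti aldol of an N-acyloxazolidinone: soft enolisation gives the Z enolate chelated to magnesium, the aldehyde adds through a boat-like transition state on the face opposite the auxiliary benzyl group and TMSCl traps the aldolate, which should set C2 as R and C3 as S (2,3-anti).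

Step 6
Reactants: 11 the anti aldol adduct
Product: 12 (1S,2S)-1-(4-benzyloxy-3-methoxyphenyl)-2-[5-bromo-3-methoxy-2-(triisopropylsilyloxy)phenyl]propane-1,3-diol
Conditions: LiBH4, MeOH, THF, 0 °C
Reagents that add atoms: none
Why: Reductive removal of the auxiliary with LiBH4 turns the imide carbonyl into the primary alcohol without touching the two stereocentres, the aryl bromide or the aryl silyl ether.

Step 7
Reactants: 12 the (1S,2S)-diol
Product: 13 (1S,2S)-1-(4-benzyloxy-3-methoxyphenyl)-2-[5-bromo-3-methoxy-2-(triisopropylsilyloxy)phenyl]-1,3-bis(tert-butyldimethylsilyloxy)propane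
Conditions: TBSOTf, 2,6-lutidine, CH2Cl2, −78 to 0 °C
Reagents that add atoms: tert-butyldimethylsilyl triflate, CC(C)(C)[Si](C)(C)OS(=O)(=O)C(F)(F)F
Why: Silylation of the primary and the hindered benzylic secondary alcohol with the silyl triflate under basic, non-ionising conditions gives the fully protected ring A/B coupling partner.

Step 8
Reactants: 8 (4S)-4-benzyl-3-{2-[5-bromo-3-methoxy-2-(triisopropylsilyloxy)phenyl]acetyl}oxazolidin-2-one; 9 4-benzyloxy-3-methoxybenzaldehyde
Product: 14 (4S)-4-benzyl-3-{(2S,3S)-3-(4-benzyloxy-3-methoxyphenyl)-2-[5-bromo-3-methoxy-2-(triisopropylsilyloxy)phenyl]-3-hydroxypropanoyl}oxazolidin-2-one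
Conditions: Bu2BOTf, i-Pr2NEt, CH2Cl2, −78 to 0 °C; then 9, −78 to 0 °C; work-up pH 7 buffer, MeOH, H2O2
Reagents that add atoms: none
Why: Evans syn aldol: the Z dibutylboron enolate reacts through a closed chair transition state on the face away from the auxiliary benzyl group, which should set C2 and C3 both as S (2,3-syn), C2 being the future C3 of the dihydrobenzofuran.

Step 9
Reactants: 14 the syn aldol adduct
Product: 15 (1S,2R)-1-(4-benzyloxy-3-methoxyphenyl)-2-[5-bromo-3-methoxy-2-(triisopropylsilyloxy)phenyl]propane-1,3-diol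
Conditions: LiBH4, MeOH, THF, 0 °C
Reagents that add atoms: none
Why: Reductive cleavage of the imide with LiBH4 releases the auxiliary and gives the 1,3-diol with both stereocentres intact.

Step 10
Reactants: 15 the (1S,2R)-diol
Product: 17 [(2S,3R)-2-(4-benzyloxy-3-methoxyphenyl)-5-bromo-7-methoxy-2,3-dihydrobenzofuran-3-yl]methanol, via free phenol diol 16 (not isolated)
Conditions: Bu4NF, THF, 0 °C; then TsOH·H2O, rt
Reagents that add atoms: none
Why: Fluoride frees the ring C phenol and acid then ionises the p-alkoxybenzylic alcohol to a stabilised cation that the phenol traps in a 5-exo dehydrative etherification; under reversible ionisation the aryl group settles trans to the CH2OH on C3, so the aldol-derived C3 (R) fixes C2 as S.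

Step 11
Reactants: 17 the dihydrobenzofuran alcohol
Product: 18 (2S,3R)-2-(4-benzyloxy-3-methoxyphenyl)-5-bromo-3-[(tert-butyldiphenylsilyloxy)methyl]-7-methoxy-2,3-dihydrobenzofuran
Conditions: TBDPSCl, imidazole, DMF, rt
Reagents that add atoms: tert-butylchlorodiphenylsilane, CC(C)(C)[Si](Cl)(c1ccccc1)c1ccccc1
Why: Silylation of the primary alcohol as the TBDPS ether, which should withstand the Lewis acid, hydride and dilute-acid steps that follow and leave only the homopropargylic hydroxyl free at the key step.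

Step 12
Reactants: 19 (R)-4-benzyl-2-oxazolidinone; 20 acryloyl chloride
Product: 21 (4R)-3-acryloyl-4-benzyloxazolidin-2-one
Conditions: n-BuLi, THF, −78 °C; then 20, −78 °C
Reagents that add atoms: none
Why: N-acylation of the lithiated oxazolidinone with the acid chloride at low temperature, which limits polymerisation of the acrylimide.

Step 13
Reactants: 18 the ring C bromide; 21 (4R)-3-acryloyl-4-benzyloxazolidin-2-one
Product: 22 (4R)-4-benzyl-3-[(E)-3-(DBF)prop-2-enoyl]oxazolidin-2-one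
Conditions: Pd2(dba)3, P(t-Bu)3·HBF4, Cy2NMe, dioxane, 70 °C
Reagents that add atoms: none
Why: Mizoroki–Heck coupling of the electron-rich aryl bromide with the acrylimide under zerovalent palladium and a bulky electron-rich phosphine gives the E-cinnamoyl imide by syn insertion and syn β-hydride elimination.

Step 14
Reactants: 22 the cinnamoyl imide
Product: 23 (4R)-4-benzyl-3-[3-(DBF)propanoyl]oxazolidin-2-one
Conditions: H2 (1 atm), 10% Pd/C, Ph2S (cat.), EtOAc, rt
Reagents that add atoms: none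
Why: Alkene hydrogenation over sulfide-poisoned Pd/C, which should saturate the conjugated C=C while leaving the aryl benzyl ethers and the benzylic C–O bond of the dihydrobenzofuran intact.

Step 15
Reactants: 23 the propanoyl imide
Product: 24 (4R)-4-benzyl-3-[(2S)-3-hydroxy-2-(DBF-methyl)propanoyl]oxazolidin-2-one
Conditions: TiCl4, i-Pr2NEt, CH2Cl2, 0 °C; then 1,3,5-trioxane, TiCl4, 0 °C
Reagents that add atoms: 1,3,5-trioxane, C1OCOCO1
Why: Auxiliary-controlled hydroxymethylation of the chelated Z titanium enolate with formaldehyde released from trioxane; the electrophile enters opposite the benzyl group of the (R)-oxazolidinone, which should set the new centre as S (it becomes Cβ, R in the lactone).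

Step 16
Reactants: 24 the hydroxymethyl imide
Product: 25 (2S)-3-hydroxy-N-methoxy-N-methyl-2-(DBF-methyl)propanamide
Conditions: MeNH(OMe)·HCl, AlMe3, CH2Cl2, −10 °C to rt
Reagents that add atoms: N,O-dimethylhydroxylamine hydrochloride, CNOC.Cl
Why: Aluminium amide transamidation of the β-hydroxy imide to the Weinreb amide, assisted by the free hydroxyl, releases the auxiliary without disturbing the α-centre.

Step 17
Reactants: 25 the hydroxy Weinreb amide
Product: 26 (2S)-N-methoxy-N-methyl-2-(DBF-methyl)-3-(triethylsilyloxy)propanamide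
Conditions: TESCl, imidazole, CH2Cl2, 0 °C
Reagents that add atoms: chlorotriethylsilane, CC[Si](Cl)(CC)CC
Why: Silylation of the primary alcohol as a triethylsilyl ether, chosen because dilute acid can later remove it while the TBDPS ether stays.

Step 18
Reactants: 26 the silylated Weinreb amide
Product: 29 (2R)-2-(DBF-methyl)but-3-yn-1-ol, via aldehyde 27 (not isolated), via triethylsilyl-protected alkyne 28 (not isolated)
Conditions: i-Bu2AlH, CH2Cl2, −78 °C; then MeOH, K2CO3, dimethyl (1-diazo-2-oxopropyl)phosphonate, 0 °C to rt; then 1 M HCl, rt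
Reagents that add atoms: dimethyl (1-diazo-2-oxopropyl)phosphonate, CC(=O)C(=[N+]=[N-])P(=O)(OC)OC
Why: Weinreb amide reduction stops at the chelated hemiaminal and releases the aldehyde on methanol quench, Seyferth–Gilbert homologation with the Ohira–Bestmann reagent gives the terminal alkyne, and dilute acid then cleaves only the triethylsilyl ether.

Step 19
Reactants: 13 the ring A/B bromide; 29 (2R)-2-(DBF-methyl)but-3-yn-1-ol
Product: 30 (2R)-4-(ArL)-2-(DBF-methyl)but-3-yn-1-ol
Conditions: PdCl2(PhCN)2, P(t-Bu)3·HBF4, CuI, i-Pr2NH, dioxane, rt to 40 °C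
Reagents that add atoms: none
Why: Sonogashira coupling under zerovalent palladium with a bulky phosphine and CuI joins the electron-rich aryl bromide to the terminal alkyne, and the amine base affects neither the free primary alcohol nor the propargylic stereocentre.

Step 20
Reactants: 30 (2R)-4-(ArL)-2-(DBF-methyl)but-3-yn-1-ol; 31 carbon monoxide
Product: 32 (3E,4R)-3-(ArL-methylidene)-4-(DBF-methyl)oxolan-2-one
Conditions: PdCl2(PPh3)2, SnCl2, CO (7 atm), MeCN/THF, 75 °C
Reagents that add atoms: none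
Why: The free primary alcohol, CO and divalent palladium (carrying a trichlorostannyl ligand) should form an alkoxycarbonylpalladium species that adds syn across the tethered alkyne, with the acyl carbon bonding to the alkyne carbon next to Cβ; protonolysis of the vinyl–palladium bond with retention then releases the lactone and returns divalent palladium. The closest known reaction type is the palladium-catalysed cyclocarbonylation of but-3-yn-1-ols, internal alkynes included, to α-alkylidene-γ-butyrolactones. The lactone ring closes in the 5-exo-dig mode, because the 6-endo alternative would need a trans double bond inside the ring after syn addition. No stereocentre is formed: Cβ is already in place and is not enolisable here, and the syn addition fixes the E geometry with the aryl group trans to the carbonyl. The step needs chemoselectivity for a single hydroxyl, secured because every other oxygen is silylated or benzylated, and regioselectivity, secured by the two-carbon tether between the hydroxyl and the alkyne.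

Step 21
Reactants: 32 the E-benzylidene lactone
Product: 34 (3R,4R)-3-(ArL-methyl)-4-(DBF-methyl)oxolan-2-one, via cis lactone 33 (not isolated)
Conditions: NiCl2·6H2O (cat.), NaBH4, THF/MeOH, 0 °C; then DBU, toluene, 60 °C
Reagents that add atoms: none
Why: Nickel boride conjugate reduction of the benzylidene lactone followed by base equilibration through the lactone enolate should set Cα as R under thermodynamic control, trans to the substituent on Cβ as in the more stable 3,4-dibenzyl butyrolactones.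

Step 22
Reactants: 34 the protected trans lactone
Product: 35 (3R,4R)-3-{3-[(1S,2S)-1-(4-benzyloxy-3-methoxyphenyl)-1,3-dihydroxypropan-2-yl]-4-hydroxy-5-methoxybenzyl}-4-{[(2S,3R)-2-(4-benzyloxy-3-methoxyphenyl)-3-(hydroxymethyl)-7-methoxy-2,3-dihydrobenzofuran-5-yl]methyl}oxolan-2-one
Conditions: Bu4NF, AcOH, THF, rt to 40 °C
Reagents that add atoms: none
Why: Fluoride desilylation removes the aryl TIPS, both TBS and the TBDPS ethers in one operation, and acetic acid buffering should keep the lactone closed and the benzylic carbinol configurationally intact.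

Step 23
Reactants: 35 the bis(benzyl ether)
Product: 36 (3R,4R)-3-{3-[(1S,2S)-1,3-dihydroxy-1-(4-hydroxy-3-methoxyphenyl)propan-2-yl]-4-hydroxy-5-methoxybenzyl}-4-{[(2S,3R)-2-(4-hydroxy-3-methoxyphenyl)-3-(hydroxymethyl)-7-methoxy-2,3-dihydrobenzofuran-5-yl]methyl}oxolan-2-one (CNP0186558.2)
Conditions: H2 (1 atm), 10% Pd/C, EtOAc/MeOH, rt
Reagents that add atoms: none
Why: Hydrogenolysis of the two aryl benzyl ethers under neutral conditions avoids the acid that would close the ring B phenol onto the benzylic carbinol and should leave the benzylic alcohol and the dihydrobenzofuran untouched.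

**Compound list**

1 | 5-bromo-2-hydroxy-3-methoxybenzaldehyde | COc1cc(Br)cc(C=O)c1O | starting material
2 | 5-bromo-3-methoxy-2-(triisopropylsilyloxy)benzaldehyde | COc1cc(Br)cc(C=O)c1O[Si](C(C)C)(C(C)C)C(C)C | intermediate
3 | [4-bromo-2-methoxy-6-(2-methoxyethenyl)phenoxy]triisopropylsilane (E/Z mixture) | COC=Cc1cc(Br)cc(OC)c1O[Si](C(C)C)(C(C)C)C(C)C | intermediate
4 | 2-[5-bromo-3-methoxy-2-(triisopropylsilyloxy)phenyl]acetaldehyde | O=CCc1cc(Br)cc(OC)c1O[Si](C(C)C)(C(C)C)C(C)C | intermediate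
5 | 2-[5-bromo-3-methoxy-2-(triisopropylsilyloxy)phenyl]acetic acid | OC(=O)Cc1cc(Br)cc(OC)c1O[Si](C(C)C)(C(C)C)C(C)C | intermediate
6 | (S)-4-benzyl-2-oxazolidinone | O=C1N[C@@H](Cc2ccccc2)CO1 | starting material
7 | mixed anhydride of acid 5 with pivalic acid | COc1cc(Br)cc(CC(=O)OC(=O)C(C)(C)C)c1O[Si](C(C)C)(C(C)C)C(C)C | intermediate
8 | (4S)-4-benzyl-3-{2-[5-bromo-3-methoxy-2-(triisopropylsilyloxy)phenyl]acetyl}oxazolidin-2-one | COc1cc(Br)cc(CC(=O)N2[C@@H](Cc3ccccc3)COC2=O)c1O[Si](C(C)C)(C(C)C)C(C)C | intermediate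
9 | 4-benzyloxy-3-methoxybenzaldehyde | COc1cc(C=O)ccc1OCc1ccccc1 | starting material
10 | 3-O-trimethylsilyl ether of anti adduct 11 | COc1cc([C@@H](O[Si](C)(C)C)[C@H](C(=O)N2[C@@H](Cc3ccccc3)COC2=O)c2cc(Br)cc(OC)c2O[Si](C(C)C)(C(C)C)C(C)C)ccc1OCc1ccccc1 | intermediate
11 | (4S)-4-benzyl-3-{(2R,3S)-3-(4-benzyloxy-3-methoxyphenyl)-2-[5-bromo-3-methoxy-2-(triisopropylsilyloxy)phenyl]-3-hydroxypropanoyl}oxazolidin-2-one | COc1cc([C@@H](O)[C@H](C(=O)N2[C@@H](Cc3ccccc3)COC2=O)c2cc(Br)cc(OC)c2O[Si](C(C)C)(C(C)C)C(C)C)ccc1OCc1ccccc1 | intermediate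
12 | (1S,2S)-1-(4-benzyloxy-3-methoxyphenyl)-2-[5-bromo-3-methoxy-2-(triisopropylsilyloxy)phenyl]propane-1,3-diol | COc1cc([C@@H](O)[C@H](CO)c2cc(Br)cc(OC)c2O[Si](C(C)C)(C(C)C)C(C)C)ccc1OCc1ccccc1 | intermediate
13 | (1S,2S)-1-(4-benzyloxy-3-methoxyphenyl)-2-[5-bromo-3-methoxy-2-(triisopropylsilyloxy)phenyl]-1,3-bis(tert-butyldimethylsilyloxy)propane | COc1cc([C@@H](O[Si](C)(C)C(C)(C)C)[C@H](CO[Si](C)(C)C(C)(C)C)c2cc(Br)cc(OC)c2O[Si](C(C)C)(C(C)C)C(C)C)ccc1OCc1ccccc1 | intermediate
14 | (4S)-4-benzyl-3-{(2S,3S)-3-(4-benzyloxy-3-methoxyphenyl)-2-[5-bromo-3-methoxy-2-(triisopropylsilyloxy)phenyl]-3-hydroxypropanoyl}oxazolidin-2-one | COc1cc([C@@H](O)[C@@H](C(=O)N2[C@@H](Cc3ccccc3)COC2=O)c2cc(Br)cc(OC)c2O[Si](C(C)C)(C(C)C)C(C)C)ccc1OCc1ccccc1 | intermediate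
15 | (1S,2R)-1-(4-benzyloxy-3-methoxyphenyl)-2-[5-bromo-3-methoxy-2-(triisopropylsilyloxy)phenyl]propane-1,3-diol | COc1cc([C@@H](O)[C@@H](CO)c2cc(Br)cc(OC)c2O[Si](C(C)C)(C(C)C)C(C)C)ccc1OCc1ccccc1 | intermediate
16 | (1S,2R)-1-(4-benzyloxy-3-methoxyphenyl)-2-(5-bromo-2-hydroxy-3-methoxyphenyl)propane-1,3-diol | COc1cc([C@@H](O)[C@@H](CO)c2cc(Br)cc(OC)c2O)ccc1OCc1ccccc1 | intermediate
17 | [(2S,3R)-2-(4-benzyloxy-3-methoxyphenyl)-5-bromo-7-methoxy-2,3-dihydrobenzofuran-3-yl]methanol | Brc1cc(OC)c2c(c1)[C@H](CO)[C@@H](c1ccc(OCc3ccccc3)c(OC)c1)O2 | intermediate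
18 | (2S,3R)-2-(4-benzyloxy-3-methoxyphenyl)-5-bromo-3-[(tert-butyldiphenylsilyloxy)methyl]-7-methoxy-2,3-dihydrobenzofuran | Brc1cc(OC)c2c(c1)[C@H](CO[Si](c1ccccc1)(c1ccccc1)C(C)(C)C)[C@@H](c1ccc(OCc3ccccc3)c(OC)c1)O2 | intermediate
19 | (R)-4-benzyl-2-oxazolidinone | O=C1N[C@H](Cc2ccccc2)CO1 | starting material
20 | acryloyl chloride | C=CC(Cl)=O | starting material
21 | (4R)-3-acryloyl-4-benzyloxazolidin-2-one | C=CC(=O)N1[C@H](Cc2ccccc2)COC1=O | intermediate
22 | (4R)-4-benzyl-3-[(E)-3-(DBF)prop-2-enoyl]oxazolidin-2-one | O=C(/C=C/c1cc(OC)c2c(c1)[C@H](CO[Si](c1ccccc1)(c1ccccc1)C(C)(C)C)[C@@H](c1ccc(OCc3ccccc3)c(OC)c1)O2)N1[C@H](Cc2ccccc2)COC1=O | intermediate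
23 | (4R)-4-benzyl-3-[3-(DBF)propanoyl]oxazolidin-2-one | O=C(CCc1cc(OC)c2c(c1)[C@H](CO[Si](c1ccccc1)(c1ccccc1)C(C)(C)C)[C@@H](c1ccc(OCc3ccccc3)c(OC)c1)O2)N1[C@H](Cc2ccccc2)COC1=O | intermediate
24 | (4R)-4-benzyl-3-[(2S)-3-hydroxy-2-(DBF-methyl)propanoyl]oxazolidin-2-one | O=C([C@H](CO)Cc1cc(OC)c2c(c1)[C@H](CO[Si](c1ccccc1)(c1ccccc1)C(C)(C)C)[C@@H](c1ccc(OCc3ccccc3)c(OC)c1)O2)N1[C@H](Cc2ccccc2)COC1=O | intermediate
25 | (2S)-3-hydroxy-N-methoxy-N-methyl-2-(DBF-methyl)propanamide | CON(C)C(=O)[C@H](CO)Cc1cc(OC)c2c(c1)[C@H](CO[Si](c1ccccc1)(c1ccccc1)C(C)(C)C)[C@@H](c1ccc(OCc3ccccc3)c(OC)c1)O2 | intermediate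
26 | (2S)-N-methoxy-N-methyl-2-(DBF-methyl)-3-(triethylsilyloxy)propanamide | CON(C)C(=O)[C@H](CO[Si](CC)(CC)CC)Cc1cc(OC)c2c(c1)[C@H](CO[Si](c1ccccc1)(c1ccccc1)C(C)(C)C)[C@@H](c1ccc(OCc3ccccc3)c(OC)c1)O2 | intermediate
27 | (2S)-2-(DBF-methyl)-3-(triethylsilyloxy)propanal | O=C[C@H](CO[Si](CC)(CC)CC)Cc1cc(OC)c2c(c1)[C@H](CO[Si](c1ccccc1)(c1ccccc1)C(C)(C)C)[C@@H](c1ccc(OCc3ccccc3)c(OC)c1)O2 | intermediate
28 | triethyl{[(2R)-2-(DBF-methyl)but-3-yn-1-yl]oxy}silane | C#C[C@H](CO[Si](CC)(CC)CC)Cc1cc(OC)c2c(c1)[C@H](CO[Si](c1ccccc1)(c1ccccc1)C(C)(C)C)[C@@H](c1ccc(OCc3ccccc3)c(OC)c1)O2 | intermediate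
29 | (2R)-2-(DBF-methyl)but-3-yn-1-ol | C#C[C@H](CO)Cc1cc(OC)c2c(c1)[C@H](CO[Si](c1ccccc1)(c1ccccc1)C(C)(C)C)[C@@H](c1ccc(OCc3ccccc3)c(OC)c1)O2 | intermediate
30 | (2R)-4-(ArL)-2-(DBF-methyl)but-3-yn-1-ol | COc1cc([C@@H](O[Si](C)(C)C(C)(C)C)[C@H](CO[Si](C)(C)C(C)(C)C)c2cc(C#C[C@H](CO)Cc3cc(OC)c4c(c3)[C@H](CO[Si](c5ccccc5)(c5ccccc5)C(C)(C)C)[C@@H](c3ccc(OCc5ccccc5)c(OC)c3)O4)cc(OC)c2O[Si](C(C)C)(C(C)C)C(C)C)ccc1OCc1ccccc1 | intermediate
31 | carbon monoxide | [C-]#[O+] | starting material
32 | (3E,4R)-3-(ArL-methylidene)-4-(DBF-methyl)oxolan-2-one | COc1cc([C@@H](O[Si](C)(C)C(C)(C)C)[C@H](CO[Si](C)(C)C(C)(C)C)c2cc(/C=C3/C(=O)OC[C@@H]3Cc3cc(OC)c4c(c3)[C@H](CO[Si](c5ccccc5)(c5ccccc5)C(C)(C)C)[C@@H](c3ccc(OCc5ccccc5)c(OC)c3)O4)cc(OC)c2O[Si](C(C)C)(C(C)C)C(C)C)ccc1OCc1ccccc1 | intermediate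
33 | (3S,4R)-3-(ArL-methyl)-4-(DBF-methyl)oxolan-2-one (cis) | COc1cc([C@@H](O[Si](C)(C)C(C)(C)C)[C@H](CO[Si](C)(C)C(C)(C)C)c2cc(C[C@@H]3C(=O)OC[C@@H]3Cc3cc(OC)c4c(c3)[C@H](CO[Si](c5ccccc5)(c5ccccc5)C(C)(C)C)[C@@H](c3ccc(OCc5ccccc5)c(OC)c3)O4)cc(OC)c2O[Si](C(C)C)(C(C)C)C(C)C)ccc1OCc1ccccc1 | intermediate
34 | (3R,4R)-3-(ArL-methyl)-4-(DBF-methyl)oxolan-2-one (trans) | COc1cc([C@@H](O[Si](C)(C)C(C)(C)C)[C@H](CO[Si](C)(C)C(C)(C)C)c2cc(C[C@H]3C(=O)OC[C@@H]3Cc3cc(OC)c4c(c3)[C@H](CO[Si](c5ccccc5)(c5ccccc5)C(C)(C)C)[C@@H](c3ccc(OCc5ccccc5)c(OC)c3)O4)cc(OC)c2O[Si](C(C)C)(C(C)C)C(C)C)ccc1OCc1ccccc1 | intermediate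
35 | (3R,4R)-3-{3-[(1S,2S)-1-(4-benzyloxy-3-methoxyphenyl)-1,3-dihydroxypropan-2-yl]-4-hydroxy-5-methoxybenzyl}-4-{[(2S,3R)-2-(4-benzyloxy-3-methoxyphenyl)-3-(hydroxymethyl)-7-methoxy-2,3-dihydrobenzofuran-5-yl]methyl}oxolan-2-one | COc1cc([C@@H](O)[C@H](CO)c2cc(C[C@H]3C(=O)OC[C@@H]3Cc3cc(OC)c4c(c3)[C@H](CO)[C@@H](c3ccc(OCc5ccccc5)c(OC)c3)O4)cc(OC)c2O)ccc1OCc1ccccc1 | intermediate
36 | (3R,4R)-3-{3-[(1S,2S)-1,3-dihydroxy-1-(4-hydroxy-3-methoxyphenyl)propan-2-yl]-4-hydroxy-5-methoxybenzyl}-4-{[(2S,3R)-2-(4-hydroxy-3-methoxyphenyl)-3-(hydroxymethyl)-7-methoxy-2,3-dihydrobenzofuran-5-yl]methyl}oxolan-2-one (CNP0186558.2) | COc1cc([C@@H](O)[C@H](CO)c2cc(C[C@H]3C(=O)OC[C@@H]3Cc3cc(OC)c4c(c3)[C@H](CO)[C@@H](c3ccc(O)c(OC)c3)O4)cc(OC)c2O)ccc1O | target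

**Step count**

Total: 23 steps. Longest linear sequence: 19 steps (1, 2, 3, 4, 8, 9, 10, 11, 13, 14, 15, 16, 17, 18, 19, 20, 21, 22, 23).

**Steps most likely to fail**

Step 20. The syn addition of the alkoxycarbonylpalladium species across the hindered aryl alkyne may be slow. In that case chloride and tin Lewis acidity could ionise the benzylic silyl ether of the ring A/B half, or 5-endo oxypalladation of the alkyne could compete with CO insertion. The fallback changes the order of bond formation while CO still supplies the carbonyl carbon, and it makes step 19 unnecessary. It sets out from alkynol 29, which carries a terminal alkyne and no acid-labile benzylic ether. Under the same PdCl2(PPh3)2/SnCl2/CO conditions 29 should cyclise to (4R)-3-methylidene-4-(DBF-methyl)oxolan-2-one F1. A Mizoroki–Heck arylation of F1 with bromide 13 (Pd(OAc)2, P(o-tol)3, Et3N, DMF, 90 °C) should then give the E-benzylidene lactone by syn insertion and β-hydride elimination from the new benzylic carbon. The route is rejoined at 32.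

Step 5. Enolisation and addition of the hindered ortho-silyloxy arylacetyl imide to an electron-rich aldehyde may give poor anti or facial selectivity, or the aldol may revert before silyl trapping. The fallback builds the diol by the reliable syn aldol and then inverts the carbinol. It sets out from acid 5, which is coupled as in step 4 (through anhydride 7) with (R)-4-benzyl-2-oxazolidinone 19 to give the enantiomeric imide (4R)-4-benzyl-3-{2-[5-bromo-3-methoxy-2-(triisopropylsilyloxy)phenyl]acetyl}oxazolidin-2-one F2. A boron-mediated syn aldol with 9 (Bu2BOTf, i-Pr2NEt) should give the (2R,3R) adduct F3. LiBH4 then gives the (1R,2S)-diol F4. Double Mitsunobu esterification with chloroacetic acid (PPh3, DIAD, THF) acylates the primary alcohol and inverts the benzylic carbinol, giving the (1S,2S)-bis(chloroacetate) F5. K2CO3 in MeOH at 0 °C releases the (1S,2S)-diol, and the route is rejoined at 12.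

Step 15. TiCl4 may ionise the benzylic C2–O bond of the dihydrobenzofuran, with ring opening and loss of the trans relationship, or may cleave the guaiacyl benzyl ether by chelation before the enolate is alkylated. The fallback replaces enolate alkylation by enamine catalysis and needs no strong Lewis acid. It sets out from bromide 18. A Heck reaction with allyl alcohol (Pd(OAc)2, Bu4NCl, NaHCO3, DMF, 50 °C) should give 3-(DBF)propanal F6. α-Hydroxymethylation of F6 with aqueous formaldehyde, catalysed by (R)-α,α-diphenylprolinol trimethylsilyl ether, should give (2S)-3-hydroxy-2-(DBF-methyl)propanal F7, with the electrophile entering the enamine face away from the diarylmethyl group. Immediate silylation (TESCl, imidazole) gives the aldehyde, and the route is rejoined at 27, which goes on through the homologation and acid stages of step 18.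

Further compounds
F1 | step 20 | (4R)-3-methylidene-4-(DBF-methyl)oxolan-2-one | C=C1C(=O)OC[C@@H]1Cc1cc(OC)c2c(c1)[C@H](CO[Si](c1ccccc1)(c1ccccc1)C(C)(C)C)[C@@H](c1ccc(OCc3ccccc3)c(OC)c1)O2
F2 | step 5 | (4R)-4-benzyl-3-{2-[5-bromo-3-methoxy-2-(triisopropylsilyloxy)phenyl]acetyl}oxazolidin-2-one | COc1cc(Br)cc(CC(=O)N2[C@H](Cc3ccccc3)COC2=O)c1O[Si](C(C)C)(C(C)C)C(C)C
F3 | step 5 | (4R)-4-benzyl-3-{(2R,3R)-3-(4-benzyloxy-3-methoxyphenyl)-2-[5-bromo-3-methoxy-2-(triisopropylsilyloxy)phenyl]-3-hydroxypropanoyl}oxazolidin-2-one | COc1cc([C@H](O)[C@H](C(=O)N2[C@H](Cc3ccccc3)COC2=O)c2cc(Br)cc(OC)c2O[Si](C(C)C)(C(C)C)C(C)C)ccc1OCc1ccccc1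
F4 | step 5 | (1R,2S)-1-(4-benzyloxy-3-methoxyphenyl)-2-[5-bromo-3-methoxy-2-(triisopropylsilyloxy)phenyl]propane-1,3-diol | COc1cc([C@H](O)[C@H](CO)c2cc(Br)cc(OC)c2O[Si](C(C)C)(C(C)C)C(C)C)ccc1OCc1ccccc1
F5 | step 5 | (1S,2S)-1-(4-benzyloxy-3-methoxyphenyl)-2-[5-bromo-3-methoxy-2-(triisopropylsilyloxy)phenyl]propane-1,3-diyl bis(chloroacetate) | COc1cc([C@@H](OC(=O)CCl)[C@H](COC(=O)CCl)c2cc(Br)cc(OC)c2O[Si](C(C)C)(C(C)C)C(C)C)ccc1OCc1ccccc1
F6 | step 15 | 3-(DBF)propanal | O=CCCc1cc(OC)c2c(c1)[C@H](CO[Si](c1ccccc1)(c1ccccc1)C(C)(C)C)[C@@H](c1ccc(OCc3ccccc3)c(OC)c1)O2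
F7 | step 15 | (2S)-3-hydroxy-2-(DBF-methyl)propanal | O=C[C@H](CO)Cc1cc(OC)c2c(c1)[C@H](CO[Si](c1ccccc1)(c1ccccc1)C(C)(C)C)[C@@H](c1ccc(OCc3ccccc3)c(OC)c1)O2
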